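## Retrosynthetic overview
1. The C4 ketone of the target is carried as a spiro-1,3-dithiane and released last, under acid. In base the free chromanone would lose its C2 configuration through E1cB ring opening and reclosure.
2. Ring A is bought. Ring B, the only ring built, is cut at two bonds at once: O1–C8a (SNAr on a C–F bond) and C3–C4 (key bond).
3. For the key bond, the formyl carbon of 4-fluoro-3-formylbenzoic acid becomes a nucleophile as its lithiated dithiane (an aroyl anion), with the acid carried unprotected as the carboxylate. It attacks the CH2 of an (S)-2,2-disubstituted epoxide, so two naturally electrophilic carbons are joined.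
4. The (S)-epoxide comes from (E)-geranylacetone plus CH2 by catalytic asymmetric Corey–Chaykovsky epoxidation. The C2–O bond set there is never broken again.

Assumption: single-isomer (E)-geranylacetone is bought, and the (S)-BINOL form of the La/Li catalyst is taken to give the (S)-epoxide; if the sense proves opposite, (R)-BINOL is used.

## Route

Step 1
Reactants: 1 (E)-geranylacetone, (5E)-6,10-dimethylundeca-5,9-dien-2-one
Product: 2 (2S)-2-[(3E)-4,8-dimethylnona-3,7-dien-1-yl]-2-methyloxirane
Conditions: Me3S(O)I, NaH, THF, reflux (ylide solution, 1.2 equiv); LaLi3[(S)-binaphthoxide]3 (5 mol %, from La(Oi-Pr)3, (S)-BINOL, n-BuLi), [2,4,6-(MeO)3C6H2]3P=O (5 mol %), MS 5 Å, THF, rt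
Reagents that add atoms: trimethylsulfoxonium iodide, C[S+](C)(C)=O.[I-]
Why: This is a catalytic asymmetric Corey–Chaykovsky epoxidation in which the La/Li binaphthoxide holds the methyl ketone on La and the ylide oxygen on Li and tells CH3 from the long chain, so CH2 arrives on one face and C2 is set as (S) (methyl alkyl ketones typically give above 90 % ee), while the two trisubstituted alkenes are inert to a sulfoxonium ylide.

Step 2
Reactants: 3 4-fluoro-3-formylbenzoic acid
Product: 4 3-(1,3-dithian-2-yl)-4-fluorobenzoic acid
Conditions: HS(CH2)3SH (1.1 equiv), BF3·OEt2 (0.5 equiv), CH2Cl2–AcOH, rt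
Reagents that add atoms: propane-1,3-dithiol, SCCCS
Why: Lewis-acid-catalysed dithioacetalisation turns the formyl carbon into a Corey–Seebach acyl anion precursor, no thiolate exists under acid so the activated C–F bond is not displaced, and no stereocentre is involved.

Step 3
Reactants: 4 3-(1,3-dithian-2-yl)-4-fluorobenzoic acid (1.2 equiv); 2 (2S)-2-[(3E)-4,8-dimethylnona-3,7-dien-1-yl]-2-methyloxirane (1.0 equiv)
Product: 8 (2S)-2-[(3E)-4,8-dimethylnona-3,7-dien-1-yl]-2-methylspiro[chromane-4,2'-[1,3]dithiane]-6-carboxylic acid, via dilithio dianion 5 (not isolated), via ring-opened dilithium alkoxide 6 (not isolated), via lithium carboxylate 7 (not isolated)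
Conditions: LiN(i-Pr)2 (2.1 equiv per 4), THF, −78 to −30 °C; 2, DMPU, −30 °C to rt; KOt-Bu (2 equiv), 65 °C; then 1 M HCl, 0 °C
Reagents that add atoms: none
Why: Proposed new method: a one-flask (3+3) annulation in which the first base equivalent makes the carboxylate (inert to a hindered stabilised carbanion, and it keeps the ring too electron-rich for self-SNAr) and the second makes the 2-aryl-dithianyl anion 5, which opens the epoxide by SN2 at its unsubstituted CH2 so the C2–O bond and the (S) configuration are untouched; the tertiary alkoxide 6 then displaces the ortho fluoride (six-membered closure, Thorpe–Ingold help from two quaternary carbons, σ-complex stabilised by the para carboxylate, K+ raising alkoxide reactivity), and because C4 stays a dithioketal neither retro-aldol cleavage nor E1cB racemisation is possible; the closest known reaction types are the Corey–Seebach dithiane/epoxide coupling and the intramolecular SNAr synthesis of chromans from 3-(2-fluorophenyl)propanols.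

Step 4
Reactants: 8 (2S)-2-[(3E)-4,8-dimethylnona-3,7-dien-1-yl]-2-methylspiro[chromane-4,2'-[1,3]dithiane]-6-carboxylic acid
Product: 9 (2S)-2-[(3E)-4,8-dimethylnona-3,7-dien-1-yl]-2-methyl-4-oxo-3,4-dihydro-2H-chromene-6-carboxylic acid (target)
Conditions: PhI(OCOCF3)2 (1.5 equiv), MeCN–H2O 9:1, 0 °C, 15 min, dark
Reagents that add atoms: water, O
Why: In this oxidative dithiane hydrolysis the trivalent iodine reagent attacks sulfur far faster than the trisubstituted alkenes or the electron-poor arene, water takes the benzylic thionium ion to the ketone, and the cold acidic medium gives the base-triggered E1cB opening of ring B no chance, so (S) at C2 is kept.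

## Compound list
1 | (E)-geranylacetone, (5E)-6,10-dimethylundeca-5,9-dien-2-one | CC(C)=CCC/C(C)=C/CCC(C)=O | starting material
2 | (2S)-2-[(3E)-4,8-dimethylnona-3,7-dien-1-yl]-2-methyloxirane | CC(C)=CCC/C(C)=C/CC[C@@]1(C)CO1 | intermediate
3 | 4-fluoro-3-formylbenzoic acid | O=Cc1cc(C(=O)O)ccc1F | starting material
4 | 3-(1,3-dithian-2-yl)-4-fluorobenzoic acid | OC(=O)c1ccc(F)c(c1)C1SCCCS1 | intermediate
5 | lithium 4-fluoro-3-(2-lithio-1,3-dithian-2-yl)benzoate (dianion of 4) | [Li+].[Li+].[O-]C(=O)c1ccc(F)c(c1)[C-]1SCCCS1 | intermediate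
6 | dilithium salt (tertiary alkoxide and carboxylate) of 4-fluoro-3-{2-[(2S,5E)-2-hydroxy-2,6,10-trimethylundeca-5,9-dien-1-yl]-1,3-dithian-2-yl}benzoic acid | [Li+].[Li+].CC(C)=CCC/C(C)=C/CC[C@@]([O-])(C)CC1(SCCCS1)c1cc(C(=O)[O-])ccc1F | intermediate
7 | lithium (2S)-2-[(3E)-4,8-dimethylnona-3,7-dien-1-yl]-2-methylspiro[chromane-4,2'-[1,3]dithiane]-6-carboxylate | [Li+].CC(C)=CCC/C(C)=C/CC[C@@]1(C)CC2(SCCCS2)c2cc(C(=O)[O-])ccc2O1 | intermediate
8 | (2S)-2-[(3E)-4,8-dimethylnona-3,7-dien-1-yl]-2-methylspiro[chromane-4,2'-[1,3]dithiane]-6-carboxylic acid | CC(C)=CCC/C(C)=C/CC[C@@]1(C)CC2(SCCCS2)c2cc(C(=O)O)ccc2O1 | intermediate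
9 | (2S)-2-[(3E)-4,8-dimethylnona-3,7-dien-1-yl]-2-methyl-4-oxo-3,4-dihydro-2H-chromene-6-carboxylic acid | CC(C)=CCC/C(C)=C/CC[C@@]1(C)CC(=O)c2cc(C(=O)O)ccc2O1 | target

## Step count and risks
Total steps: 4. Longest linear sequence: 3 (1 → 2 → 8 → 9, or 3 → 4 → 8 → 9).

**Step 3 is the most likely to fail.** The SNAr has to occur on a ring whose only para activator is a carboxylate, and a hindered carbanion has to open a 2,2-disubstituted epoxide.
- The fallback splits the cascade and activates the ring with an ester. It sets out from 6.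
- The mixture is quenched cold right after the epoxide opening to give the hydroxy acid F1.
- Me3SiCHN2 in toluene–MeOH converts it into the hydroxy methyl ester F2, in which fluorine now sits para to an ester.
- KN(SiMe3)2 in THF at 0 °C to rt closes ring B to the spiro-dithiane methyl ester F3.
- LiOH in THF–H2O saponifies F3 while C4 is still a dithioketal, so no enolate and no ring opening are possible. The route is rejoined at 8.

**Step 1 comes second.** The catalyst must distinguish CH3 from CH2, so the ee could fall short, or the sense of induction could differ from the assumed one.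
- The fallback replaces asymmetric catalysis by resolution and sets out from 1.
- A plain Corey–Chaykovsky reaction (Me3S(O)I, NaH, DMSO, rt) gives the racemic epoxide F4.
- Kinetic resolution follows with Me3SiN3 and i-PrOH (0.55 equiv each) and (salen)CrN3. This is the azide of the trivalent chromium complex of N,N'-bis(3,5-di-tert-butylsalicylidene)cyclohexane-1,2-diamine, used as the antipode that consumes the (R)-epoxide.
- The unwanted half is converted into the (R)-azido alcohol F5. The unreacted (S)-epoxide is separated by chromatography, and the route is rejoined at 2.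

**Step 4 comes third.** The oxidant could touch the two electron-rich alkenes, or thiyl species could scramble the E alkene.
- The fallback replaces the one-shot oxidative cleavage by a two-stage sulfoxide route and sets out from 8.
- NaIO4 (1.0 equiv, MeOH–H2O, 0 °C) does not react with alkenes and gives the dithiane monosulfoxide F6 as a mixture at sulfur.
- Catalytic H2SO4 in wet THF at rt then expels the sulfenic acid arm and hydrolyses the thionium ion, again without base. The route is rejoined at 9.

## Further compounds
F1 | step 3 | 4-fluoro-3-{2-[(2S,5E)-2-hydroxy-2,6,10-trimethylundeca-5,9-dien-1-yl]-1,3-dithian-2-yl}benzoic acid | CC(C)=CCC/C(C)=C/CC[C@@](O)(C)CC1(SCCCS1)c1cc(C(=O)O)ccc1F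
F2 | step 3 | methyl 4-fluoro-3-{2-[(2S,5E)-2-hydroxy-2,6,10-trimethylundeca-5,9-dien-1-yl]-1,3-dithian-2-yl}benzoate | CC(C)=CCC/C(C)=C/CC[C@@](O)(C)CC1(SCCCS1)c1cc(C(=O)OC)ccc1F
F3 | step 3 | methyl (2S)-2-[(3E)-4,8-dimethylnona-3,7-dien-1-yl]-2-methylspiro[chromane-4,2'-[1,3]dithiane]-6-carboxylate | CC(C)=CCC/C(C)=C/CC[C@@]1(C)CC2(SCCCS2)c2cc(C(=O)OC)ccc2O1
F4 | step 1 | racemic 2-[(3E)-4,8-dimethylnona-3,7-dien-1-yl]-2-methyloxirane | CC(C)=CCC/C(C)=C/CCC1(C)CO1
F5 | step 1 | (2R,5E)-1-azido-2,6,10-trimethylundeca-5,9-dien-2-ol | CC(C)=CCC/C(C)=C/CC[C@](O)(C)CN=[N+]=[N-]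
F6 | step 4 | (2S)-2-[(3E)-4,8-dimethylnona-3,7-dien-1-yl]-2-methylspiro[chromane-4,2'-[1,3]dithiane]-6-carboxylic acid 1'-oxide (mixture at sulfur) | CC(C)=CCC/C(C)=C/CC[C@@]1(C)CC2(SCCCS2=O)c2cc(C(=O)O)ccc2O1
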